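Flavonoid numbering (O1, C2, C3, C4, C4a, C5–C8, C8a; ring B primed) is used for every compound, open-chain ones included.

## The problem

Target 20 is a (2R,3R)-3-methoxyflavanone. Ring A carries methoxy groups at C5, C6 and C7; ring C holds O1, the stereocentres C2 and C3 and the C4 carbonyl; ring B, a 2,5-dihydroxy-4-methoxyphenyl group, sits on C2. The two stereocentres are adjacent and trans. C3 is α to the ketone, and C2 is a benzylic ether carbon on a very electron-rich ring. Once the flavanone exists, acid can ionise C2 and base can open ring C by β-elimination of the O1 phenoxide, and either event destroys the C2 configuration. Ring B is a hydroquinone and must stay masked to the last step; benzyl ethers are chosen because they leave under neutral, reducing conditions.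

C3 can be set first by an auxiliary and then control its neighbours. A syn aldol places a temporary hydroxyl at C4, and that hydroxyl directs hydride to C2 so that C2–OH ends up anti to C4–OH and therefore anti to C3–OMe. This is the relationship a 2,3-trans ring requires when O1 is attached with retention.

The feature that makes the key step possible is that O1 links the sp3 carbon C2 to the aromatic carbon C8a, which is ortho to the C4a–C4 bond. A C2 carbinol and a C8a bromide in an open 1,3-diol can therefore be joined by copper-catalysed O-arylation without breaking any bond to C2 or C3. C4 has to pass through that step as a carbinol, because a C2 alkoxide β to a C4 ketone would cleave by retro-aldol.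

## Retrosynthesis

**20 from 19.** The two phenolic O–CH2Ph bonds of ring B are cut. The hydroquinone is the most fragile part of the target, so it is unmasked last. Benzyl ethers survive organomagnesium reagents, hydride, hot carbonate and a periodinane, and they leave under neutral hydrogenolysis. The skeleton of 19 is unchanged but the compound is air-stable. The forward step must remove the benzyl groups faster than it cleaves the cyclic benzylic C2–O1 bond or reduces the C4 ketone.

**19 from 18.** The C4 carbonyl is traced back to a C4 carbinol. This is preferred over closing the ring at the ketone level, where the ring-closing alkoxide would fragment by retro-aldol. The carbinol 18 costs one mild oxidation, which also removes a stereocentre that has done its work. The oxidation must not enolise towards C3 or open ring C.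

**18 from 17.** The O1–C8a bond is cut. Cutting O1–C2 instead would mean displacement at an electron-rich benzylic carbon or a reversible conjugate addition, and both put C2 at risk. Cutting C4–C4a would mean an acylation of ring A under acid, which again endangers C2. The O1–C8a cut leaves every bond to C2 and C3 in place. Precursor 17 is an acyclic bromo diol in which all stereocentres sit on a freely rotating chain. The forward reaction must choose the C2 hydroxyl over the C4 hydroxyl, keep the C2 configuration and accept an electron-rich aryl bromide.

**17 from 16.** The C2–H bond is cut, leaving a C2 ketone. The C4 hydroxyl already present can deliver hydride 1,3-anti. Because C3 and C4 are syn, anti to C4–OH is also anti to C3–OMe. Making C2 by adding an aryl nucleophile to an aldehyde would offer weaker control. Ketone 16 has one stereocentre fewer and is the direct product of joining the two halves. The reduction must be highly anti-selective on a donor-substituted aryl ketone.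

**16 from 11 and 15 (15 from 14).** The C2–C1' bond is cut. The neighbouring way of joining the halves, an aldol across C2–C3, would require an enantioselective anti addition of an α-methoxy ketone enolate to an electron-rich aldehyde, for which no dependable control element exists. Forming C2–C1' needs no stereocontrol and splits the molecule into two halves of similar size. The forward step must stop at the ketone, tolerate the free C4 hydroxyl of 11 and leave the ring A bromide alone. For that reason the nucleophile 15 is a magnesium reagent and not a lithium reagent.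

**11 from 10, and 10 from 7 and 3.** The C3–C4 bond is cut as an aldol, followed by exchange of the acyl carrier. A syn glycolate aldol on an oxazolidinone is among the most predictable ways to make an α-alkoxy-β-hydroxy acyl unit. It fixes C3 absolutely and C4 as the relay centre. The methoxy group comes in with the two-carbon unit, so no selective O-methylation is ever needed. The precursors are an achiral aldehyde 3 and the glycolate imide 7 on a recoverable auxiliary. The aldol must proceed through the Z enolate and add to a di-ortho-substituted aldehyde.

**3 from 1; 7 from 4 and 5; 14 from 13 and 13 from 12.** These cuts are the formyl C–C4a bond, the N-acyl bond, the C1'–Br bond and the two O-benzyl bonds. Each forward step has a single plausible site. The two free positions of 1 are equivalent, and 13 is most activated para to its methoxy group. Compounds 1, 4, 5 and 12 are commercial.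

## Roads not taken

**Alternative 1:** The cut removes the C2–C3 bond and the C3–OMe bond together. In the forward step Rh2(OAc)4 (divalent rhodium) converts diazoketone A1 into a carbene, methanol forms an oxonium ylide, and that ylide adds to aldehyde A2. The aldehyde is activated by a BINOL complex made from Zr(OBu)4 (tetravalent zirconium). The product is the anti β-hydroxy ketone A3.
- Merits: three simple components give the whole stereodyad in one catalytic step with no auxiliary. This is about three steps shorter than the sequence used here to reach the same oxidation pattern, and that advantage is real.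
- Weak points: an ylide bearing an α-hydrogen collapses quickly by 1,2-proton shift to the plain methoxymethyl ketone. Aldehyde A2 carries three donor groups and is a poor trap. Anti selectivity and enantiocontrol for a diazoketone-derived ylide are far less secure than for aryl diazoacetates. A1 needs a hindered aroyl chloride and a diazomethane equivalent.
- Comparison: no ring closes in this step, so A3 would still need a reduction and the same copper closure. The chosen plan spends more steps but sets each centre by a reaction whose sense of induction is known in advance.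

**Alternative 2:** The cut is C4–C4a. The activated carboxyl group of acid A4 acylates the ortho carbon of its 3,4,5-trimethoxyphenyl ether and gives flavanone A5, which is identical with 19.
- Merits: the aryl ether is symmetric, so there is no regiochemical question. The ring is formed at the ketone level, which saves the reduction and reoxidation at C4. On redox economy this road is better.
- Weak points: C2 of A4 is a benzylic carbon bearing a donor-rich ring and an aryloxy group, and acylium-forming conditions are exactly those that ionise it. An activated α-methoxy acid can lose C3 through a ketene. Benzyl ethers are at risk from strong Lewis or Brønsted acids. Making A4 with a defined C2–O bond would itself need a substitution at that same labile carbon.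
- Comparison: the chosen plan closes the ring under carbonate base and never exposes the C2–O bond to acid. Its price is two redox steps.

**Alternative 3:** The cut is C3–C4. SmI2 (divalent samarium) couples the aryl aldehyde and the aliphatic aldehyde of dialdehyde A6 to give the cis-3,4-diol A7, with the C3 oxygen trans to ring B.
- Merits: one step forms a C–C bond, ring C and two stereocentres from a single preset centre. If A6 were easy to obtain, this would be the shortest ring construction of all.
- Weak points: A6 is an α-aryl-α-aryloxy acetaldehyde whose C2–H is acidic, so its configuration is fragile. Ketyls with an α-aryloxy group tend to expel aryloxide instead of coupling. A7 has two free hydroxyls, so selective methylation at C3 and oxidation at C4 must follow, and an α-hydroxy ketone does not tolerate basic methylation well.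
- Comparison: the chosen plan brings the C3 methyl ether in from the start and has no hydroxyl differentiation to solve after ring closure.

Key step: step 9

## Route

Step 1
Reactants: 1 5-bromo-1,2,3-trimethoxybenzene
Product: 3 6-bromo-2,3,4-trimethoxybenzaldehyde, via aryl chloromethyl methyl ether 2 (not isolated)
Conditions: Cl2CHOMe, TiCl4, CH2Cl2, −10 → 0 °C; then ice/H2O
Reagents that add atoms: dichloromethyl methyl ether, COC(Cl)Cl; water, O
Why: Rieche formylation (electrophilic aromatic substitution); the two free positions of 1 are equivalent and each is para to one methoxy group and ortho to another, so only one aldehyde can form, and chloro ether 2 hydrolyses on work-up.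

Step 2
Reactants: 4 (S)-4-benzyloxazolidin-2-one; 5 methoxyacetyl chloride
Product: 7 (S)-4-benzyl-3-(2-methoxyacetyl)oxazolidin-2-one, via lithium oxazolidinide 6 (not isolated)
Conditions: n-BuLi, THF, −78 °C; then 5, −78 → 0 °C
Reagents that add atoms: none
Why: N-acylation of the lithiated oxazolidinone by an acid chloride, the standard loading of an Evans auxiliary; no stereocentre is touched.

Step 3
Reactants: 7 (S)-4-benzyl-3-(2-methoxyacetyl)oxazolidin-2-one; 3 6-bromo-2,3,4-trimethoxybenzaldehyde
Product: 10 (S)-4-benzyl-3-[(2S,3R)-3-(6-bromo-2,3,4-trimethoxyphenyl)-3-hydroxy-2-methoxypropanoyl]oxazolidin-2-one, via Z boron enolate 8 (not isolated), via boron aldolate 9 (not isolated)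
Conditions: Bu2BOTf, Et3N, CH2Cl2, −78 → 0 °C; then 3, −78 → 0 °C; pH 7 buffer, MeOH, 30% H2O2, 0 °C
Reagents that add atoms: none
Why: Evans syn aldol; soft enolisation gives Z enolate 8, which adds through a Zimmerman–Traxler chair with the auxiliary carbonyl turned away from boron and the benzyl group shielding one face. The (S)-auxiliary should therefore set propanoyl C2 (flavonoid C3) as S and propanoyl C3 (flavonoid C4) as R, that is 3,4-syn.

Step 4
Reactants: 10 (S)-4-benzyl-3-[(2S,3R)-3-(6-bromo-2,3,4-trimethoxyphenyl)-3-hydroxy-2-methoxypropanoyl]oxazolidin-2-one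
Product: 11 (2S,3R)-3-(6-bromo-2,3,4-trimethoxyphenyl)-3-hydroxy-N,2-dimethoxy-N-methylpropanamide
Conditions: MeNHOMe·HCl, AlMe3, CH2Cl2, −20 → 0 °C; aq. potassium sodium tartrate
Reagents that add atoms: N,O-dimethylhydroxylamine hydrochloride, CNOC.Cl
Why: Weinreb transamination of an N-acyloxazolidinone by an aluminium amide, assisted by the free β-hydroxyl; no stereocentre is touched and auxiliary 4 is recovered.

Step 5
Reactants: 12 2-methoxyhydroquinone (2-methoxybenzene-1,4-diol)
Product: 13 1,4-bis(benzyloxy)-2-methoxybenzene
Conditions: BnBr, K2CO3, DMF, 60 °C, argon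
Reagents that add atoms: benzyl bromide, BrCc1ccccc1
Why: Williamson ether synthesis on both phenols; air is excluded because the hydroquinone oxidises readily.

Step 6
Reactants: 13 1,4-bis(benzyloxy)-2-methoxybenzene
Product: 14 1,4-bis(benzyloxy)-2-bromo-5-methoxybenzene
Conditions: NBS, MeCN, 0 °C → rt
Reagents that add atoms: N-bromosuccinimide, O=C1CCC(=O)N1Br
Why: Electrophilic aromatic bromination; the position para to the methoxy group and ortho to a benzyloxy group is the most activated and least hindered, as is usual for 1,2,4-trialkoxybenzenes.

Step 7
Reactants: 14 1,4-bis(benzyloxy)-2-bromo-5-methoxybenzene; 11 (2S,3R)-3-(6-bromo-2,3,4-trimethoxyphenyl)-3-hydroxy-N,2-dimethoxy-N-methylpropanamide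
Product: 16 (2S,3R)-1-[2,5-bis(benzyloxy)-4-methoxyphenyl]-3-(6-bromo-2,3,4-trimethoxyphenyl)-3-hydroxy-2-methoxypropan-1-one, via aryl Grignard reagent 15 (not isolated)
Conditions: 14 (2.5 equiv), Mg, BrCH2CH2Br (cat.), THF, 50 °C; solution of 15 decanted from Mg; then 11, THF, 0 °C → rt; AcOH, 0 °C
Reagents that add atoms: none
Why: Weinreb ketone synthesis; one equivalent of 15 is consumed by the hydroxyl proton (returning 13, which can be recycled) and a second adds to the amide, which stops at the ketone level. A magnesium reagent is used so that no halogen–metal exchange occurs at the ring A bromide and α-deprotonation at C3 is less likely.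

Step 8
Reactants: 16 (2S,3R)-1-[2,5-bis(benzyloxy)-4-methoxyphenyl]-3-(6-bromo-2,3,4-trimethoxyphenyl)-3-hydroxy-2-methoxypropan-1-one
Product: 17 (1R,2R,3R)-1-[2,5-bis(benzyloxy)-4-methoxyphenyl]-3-(6-bromo-2,3,4-trimethoxyphenyl)-2-methoxypropane-1,3-diol
Conditions: Me4NBH(OAc)3, MeCN/AcOH (1:1), −30 °C
Reagents that add atoms: none
Why: Evans–Saksena reduction; the C4 hydroxyl exchanges onto boron and delivers hydride intramolecularly through a chair transition state, which should give the 1,3-anti diol with C2 as R, anti to C4–OH and to C3–OMe. A Cram chelate through the C3 methoxy group favours the same face. The descriptor at the methoxy carbon changes from S to R only because the priorities change.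

Step 9
Reactants: 17 (1R,2R,3R)-1-[2,5-bis(benzyloxy)-4-methoxyphenyl]-3-(6-bromo-2,3,4-trimethoxyphenyl)-2-methoxypropane-1,3-diol
Product: 18 (2R,3S,4R)-2-[2,5-bis(benzyloxy)-4-methoxyphenyl]-3,5,6,7-tetramethoxychroman-4-ol (2,3-trans, 3,4-trans)
Conditions: CuI (10 mol %), 3,4,7,8-tetramethyl-1,10-phenanthroline (20 mol %), Cs2CO3 (2 equiv), toluene (0.02 M), 110 °C, argon
Reagents that add atoms: none
Why: Cs2CO3 generates the alkoxides; the phenanthroline-bound monovalent copper alkoxide at O–C2 adds oxidatively to the C8a–Br bond, and reductive elimination from the trivalent copper aryl alkoxide forms O1–C8a and returns monovalent copper. The closest known reaction type is the Ullmann-type copper-catalysed intramolecular O-arylation of aliphatic alcohols by aryl halides, which is used to make chromans and dihydrobenzofurans. Ring C closes as a six-membered ring by attack of the C2 oxygen on the ring A carbon C8a (a 6-exo closure onto the arene). No new stereocentre is formed; C2 keeps its configuration because the C2–O bond is never broken, and C3 and C4 are spectators (the C3 descriptor changes from R to S by priority only). The step needs site selectivity between two secondary benzylic hydroxyls, and ring size provides it: O–C2 reaches C8a in a six-membered ring, whereas O–C4 would have to close a four-membered ring, and copper held by the C4 alkoxide is released by reversible exchange. The step also needs ring closure to outrun intermolecular arylation and hydrodebromination, which dilution and the chelating ligand should secure. The benzyl and methyl ethers are inert to carbonate and copper.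

Step 10
Reactants: 18 (2R,3S,4R)-2-[2,5-bis(benzyloxy)-4-methoxyphenyl]-3,5,6,7-tetramethoxychroman-4-ol
Product: 19 (2R,3R)-2-[2,5-bis(benzyloxy)-4-methoxyphenyl]-3,5,6,7-tetramethoxychroman-4-one
Conditions: Dess–Martin periodinane, pyridine, CH2Cl2, 0 °C → rt
Reagents that add atoms: none
Why: Dess–Martin oxidation of a secondary benzylic alcohol under buffered, non-enolising conditions; the relay centre C4 is erased while C2 and C3 are untouched, and the 2,3-trans isomer is also the more stable one at C3.

Step 11
Reactants: 19 (2R,3R)-2-[2,5-bis(benzyloxy)-4-methoxyphenyl]-3,5,6,7-tetramethoxychroman-4-one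
Product: 20 (2R,3R)-2-(2,5-dihydroxy-4-methoxyphenyl)-3,5,6,7-tetramethoxychroman-4-one (CNP0150769.1)
Conditions: H2 (1 atm), Pd/C (10%), EtOAc, rt; work-up under argon
Reagents that add atoms: none
Why: Hydrogenolysis of aryl benzyl ethers over Pd/C at 1 atm is much faster than cleavage of the cyclic benzylic C2–O1 bond or reduction of the aryl ketone; the neutral reducing medium keeps the hydroquinone reduced and leaves both stereocentres alone.

## Compound list

1 | 5-bromo-1,2,3-trimethoxybenzene | COc1cc(Br)cc(OC)c1OC | starting material
2 | 1-bromo-2-[chloro(methoxy)methyl]-3,4,5-trimethoxybenzene (racemic) | COC(Cl)c1c(Br)cc(OC)c(OC)c1OC | intermediate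
3 | 6-bromo-2,3,4-trimethoxybenzaldehyde | O=Cc1c(Br)cc(OC)c(OC)c1OC | intermediate
4 | (S)-4-benzyloxazolidin-2-one | O=C1N[C@@H](Cc2ccccc2)CO1 | starting material
5 | methoxyacetyl chloride | COCC(=O)Cl | starting material
6 | N-lithio-(S)-4-benzyloxazolidin-2-one | [Li]N1C(=O)OC[C@@H]1Cc1ccccc1 | intermediate
7 | (S)-4-benzyl-3-(2-methoxyacetyl)oxazolidin-2-one | COCC(=O)N1C(=O)OC[C@@H]1Cc1ccccc1 | intermediate
8 | (S)-4-benzyl-3-[(Z)-1-(dibutylboryloxy)-2-methoxyethenyl]oxazolidin-2-one | CO/C=C(\OB(CCCC)CCCC)N1C(=O)OC[C@@H]1Cc1ccccc1 | intermediate
9 | (S)-4-benzyl-3-[(2S,3R)-3-(6-bromo-2,3,4-trimethoxyphenyl)-3-(dibutylboryloxy)-2-methoxypropanoyl]oxazolidin-2-one | O=C(N1C(=O)OC[C@@H]1Cc1ccccc1)[C@@H](OC)[C@H](OB(CCCC)CCCC)c1c(OC)c(OC)c(OC)cc1Br | intermediate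
10 | (S)-4-benzyl-3-[(2S,3R)-3-(6-bromo-2,3,4-trimethoxyphenyl)-3-hydroxy-2-methoxypropanoyl]oxazolidin-2-one | O=C(N1C(=O)OC[C@@H]1Cc1ccccc1)[C@@H](OC)[C@H](O)c1c(OC)c(OC)c(OC)cc1Br | intermediate
11 | (2S,3R)-3-(6-bromo-2,3,4-trimethoxyphenyl)-3-hydroxy-N,2-dimethoxy-N-methylpropanamide | CON(C)C(=O)[C@@H](OC)[C@H](O)c1c(OC)c(OC)c(OC)cc1Br | intermediate
12 | 2-methoxyhydroquinone (2-methoxybenzene-1,4-diol) | COc1cc(O)ccc1O | starting material
13 | 1,4-bis(benzyloxy)-2-methoxybenzene | COc1cc(OCc2ccccc2)ccc1OCc1ccccc1 | intermediate
14 | 1,4-bis(benzyloxy)-2-bromo-5-methoxybenzene | COc1cc(OCc2ccccc2)c(Br)cc1OCc1ccccc1 | intermediate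
15 | [2,5-bis(benzyloxy)-4-methoxyphenyl]magnesium bromide | COc1cc(OCc2ccccc2)c([Mg]Br)cc1OCc1ccccc1 | intermediate
16 | (2S,3R)-1-[2,5-bis(benzyloxy)-4-methoxyphenyl]-3-(6-bromo-2,3,4-trimethoxyphenyl)-3-hydroxy-2-methoxypropan-1-one | COc1cc(OCc2ccccc2)c(C(=O)[C@@H](OC)[C@H](O)c2c(OC)c(OC)c(OC)cc2Br)cc1OCc1ccccc1 | intermediate
17 | (1R,2R,3R)-1-[2,5-bis(benzyloxy)-4-methoxyphenyl]-3-(6-bromo-2,3,4-trimethoxyphenyl)-2-methoxypropane-1,3-diol (2,3-anti, 3,4-syn, 2,4-anti in flavonoid numbering) | COc1cc(OCc2ccccc2)c([C@@H](O)[C@@H](OC)[C@H](O)c2c(OC)c(OC)c(OC)cc2Br)cc1OCc1ccccc1 | intermediate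
18 | (2R,3S,4R)-2-[2,5-bis(benzyloxy)-4-methoxyphenyl]-3,5,6,7-tetramethoxychroman-4-ol | COc1cc(OCc2ccccc2)c([C@H]2Oc3cc(OC)c(OC)c(OC)c3[C@@H](O)[C@@H]2OC)cc1OCc1ccccc1 | intermediate
19 | (2R,3R)-2-[2,5-bis(benzyloxy)-4-methoxyphenyl]-3,5,6,7-tetramethoxychroman-4-one | COc1cc(OCc2ccccc2)c([C@H]2Oc3cc(OC)c(OC)c(OC)c3C(=O)[C@@H]2OC)cc1OCc1ccccc1 | intermediate
20 | (2R,3R)-2-(2,5-dihydroxy-4-methoxyphenyl)-3,5,6,7-tetramethoxychroman-4-one | COc1cc(O)c([C@H]2Oc3cc(OC)c(OC)c(OC)c3C(=O)[C@@H]2OC)cc1O | target

## Step count and risks

Total steps: 11. Longest linear sequence: 8 steps (1 → 3 → 10 → 11 → 16 → 17 → 18 → 19 → 20; the branch from 4 and 5 is equally long, the branch from 12 has 7).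

**Step 9 (key step).** Oxidative addition of copper into the electron-rich, ortho-substituted C8a–Br bond may be slow. Hydrodebromination or intermolecular etherification could then overtake ring closure, and the C4 alkoxide may hold copper unproductively. The fallback moves the closure to a different metal and catalytic cycle. Diol 17 is treated with Pd(OAc)2, 2-(di-tert-butylphosphino)-1,1'-binaphthyl and Cs2CO3 in toluene at 70 °C (Buchwald–Hartwig-type etherification). Zerovalent palladium inserts into C8a–Br whether or not an alkoxide is bound, and the bulky phosphine drives C–O reductive elimination from divalent palladium with retention at C2. This fallback sets out from 17, returns at 18 and makes no new compound.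

**Step 7.** Addition to the magnesium alkoxide of 11 may stall, and the basic reagent may cause loss of configuration at C3 by α-deprotonation or retro-aldol cleavage of the C3–C4 bond. The fallback removes the free hydroxyl for the duration of the coupling. Amide 11 is silylated (TESOTf, 2,6-lutidine, CH2Cl2, −78 °C) to the O-triethylsilyl Weinreb amide F1. This reacts with 1.3 equivalents of 15 to give the silyl-protected ketone F2. HF·pyridine in THF/pyridine at 0 °C then frees the hydroxyl and returns the route to 16.

**Step 8.** Hydride transfer to the donor-deactivated aryl ketone may be slow. Warming would erode the anti selectivity and invite acid-promoted ionisation at the benzylic carbinol carbons in AcOH. The fallback replaces hydroxyl direction by chelation control in a non-acidic medium. Ketone 16 is silylated (TBSOTf, 2,6-lutidine) to the C4 silyl ether F3. Zn(BH4)2 in Et2O at −20 °C reduces it through the Cram chelate of the C3 methoxy group to the 2,3-anti alcohol F4. Tetrabutylammonium fluoride in THF then returns the route to 17.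

**Step 11.** Over-reduction is possible, either by hydrogenolysis of the benzylic C2–O1 bond or by reduction of the C4 carbonyl, and the hydroquinone may oxidise in air during isolation. The fallback replaces hydrogenolysis by Lewis-acid debenzylation with a cation scavenger (BCl3, pentamethylbenzene, CH2Cl2, −78 °C). The low temperature is meant to spare the C5 methyl ether next to the carbonyl. This fallback runs from 19 to 20 and makes no new compound.

## Further compounds

F1 | step 7 | (2S,3R)-3-(6-bromo-2,3,4-trimethoxyphenyl)-N,2-dimethoxy-N-methyl-3-(triethylsilyloxy)propanamide | CON(C)C(=O)[C@@H](OC)[C@H](O[Si](CC)(CC)CC)c1c(OC)c(OC)c(OC)cc1Br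
F2 | step 7 | (2S,3R)-1-[2,5-bis(benzyloxy)-4-methoxyphenyl]-3-(6-bromo-2,3,4-trimethoxyphenyl)-2-methoxy-3-(triethylsilyloxy)propan-1-one | COc1cc(OCc2ccccc2)c(C(=O)[C@@H](OC)[C@H](O[Si](CC)(CC)CC)c2c(OC)c(OC)c(OC)cc2Br)cc1OCc1ccccc1
F3 | step 8 | (2S,3R)-1-[2,5-bis(benzyloxy)-4-methoxyphenyl]-3-(6-bromo-2,3,4-trimethoxyphenyl)-3-[(tert-butyldimethylsilyl)oxy]-2-methoxypropan-1-one | COc1cc(OCc2ccccc2)c(C(=O)[C@@H](OC)[C@H](O[Si](C)(C)C(C)(C)C)c2c(OC)c(OC)c(OC)cc2Br)cc1OCc1ccccc1
F4 | step 8 | (1R,2R,3R)-1-[2,5-bis(benzyloxy)-4-methoxyphenyl]-3-(6-bromo-2,3,4-trimethoxyphenyl)-3-[(tert-butyldimethylsilyl)oxy]-2-methoxypropan-1-ol | COc1cc(OCc2ccccc2)c([C@@H](O)[C@@H](OC)[C@H](O[Si](C)(C)C(C)(C)C)c2c(OC)c(OC)c(OC)cc2Br)cc1OCc1ccccc1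
F0 | step 9 | none | none
F0 | step 11 | none | none
A1 | alternative 1 | 1-(6-bromo-2,3,4-trimethoxyphenyl)-2-diazoethan-1-one | COc1cc(Br)c(C(=O)C=[N+]=[N-])c(OC)c1OC
A2 | alternative 1 | 2,5-bis(benzyloxy)-4-methoxybenzaldehyde | COc1cc(OCc2ccccc2)c(C=O)cc1OCc1ccccc1
A3 | alternative 1 | (2R,3R)-3-[2,5-bis(benzyloxy)-4-methoxyphenyl]-1-(6-bromo-2,3,4-trimethoxyphenyl)-3-hydroxy-2-methoxypropan-1-one | COc1cc(OCc2ccccc2)c([C@@H](O)[C@@H](OC)C(=O)c2c(OC)c(OC)c(OC)cc2Br)cc1OCc1ccccc1
A4 | alternative 2 | (2R,3R)-3-[2,5-bis(benzyloxy)-4-methoxyphenyl]-2-methoxy-3-(3,4,5-trimethoxyphenoxy)propanoic acid | COc1cc(OCc2ccccc2)c([C@@H](Oc2cc(OC)c(OC)c(OC)c2)[C@@H](OC)C(O)=O)cc1OCc1ccccc1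
A5 | alternative 2 | (2R,3R)-2-[2,5-bis(benzyloxy)-4-methoxyphenyl]-3,5,6,7-tetramethoxychroman-4-one | COc1cc(OCc2ccccc2)c([C@H]2Oc3cc(OC)c(OC)c(OC)c3C(=O)[C@@H]2OC)cc1OCc1ccccc1
A6 | alternative 3 | 2-{(1R)-1-[2,5-bis(benzyloxy)-4-methoxyphenyl]-2-oxoethoxy}-4,5,6-trimethoxybenzaldehyde | COc1cc(OCc2ccccc2)c([C@H](C=O)Oc2cc(OC)c(OC)c(OC)c2C=O)cc1OCc1ccccc1
A7 | alternative 3 | (2R,3S,4S)-2-[2,5-bis(benzyloxy)-4-methoxyphenyl]-5,6,7-trimethoxychroman-3,4-diol | COc1cc(OCc2ccccc2)c([C@H]2Oc3cc(OC)c(OC)c(OC)c3[C@H](O)[C@@H]2O)cc1OCc1ccccc1
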